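The oxolan-2-one ring (O1, carbonyl C2, methylidene-bearing C3, C4, chain-bearing C5) hides one molecule of CO2: O1–C2(=O) bridges the vinylic C3 and the sp3 carbon C5. The ring is therefore cut back to an acyclic alkenyl boronate whose C5 carries a mesylate of inverted configuration. In one operation, copper-catalysed carboxylation of the C3–B bond with CO2 makes C3–C2, and the acrylate oxygen so formed displaces the mesylate (5-exo-tet, inversion) to make O1–C5 and the 4,5-trans ring. The precursor arises from a borylative allene–aldehyde coupling; both carboxylic acids are unveiled together by a final Jones oxidation.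

Key step: step 6

Assumption on the chemistry: (R,R)-Ph-BPE is taken as the ligand enantiomer that delivers the (3R,4S) adduct in step 4; should the sense of induction prove opposite, its antipode is used.

Step 1
Reactants: 1 hexadecane-1,16-diol
Product: 2 16-[(tert-butyldimethylsilyl)oxy]hexadecan-1-ol
Conditions: TBSCl (1 equiv), imidazole, 1 (3 equiv, excess recovered), DMF–THF, 40 °C
Reagents that add atoms: tert-butyldimethylsilyl chloride (TBSCl), CC(C)(C)[Si](C)(C)Cl
Why: O-silylation of a primary alcohol with imidazole as base, run with excess symmetric diol so that statistical monoprotection should dominate over the bis-ether.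

Step 2
Reactants: 2 16-[(tert-butyldimethylsilyl)oxy]hexadecan-1-ol
Product: 3 16-[(tert-butyldimethylsilyl)oxy]hexadecanal
Conditions: TEMPO (10 mol %), PhI(OAc)2, CH2Cl2, rt
Reagents that add atoms: none
Why: Oxoammonium (TEMPO/PhI(OAc)2) oxidation of a primary alcohol should stop at the aldehyde under anhydrous conditions and leaves the silyl ether untouched.

Step 3
Reactants: 4 buta-2,3-dien-1-ol
Product: 5 (buta-2,3-dien-1-yloxy)(tert-butyl)dimethylsilane
Conditions: TBSCl, imidazole, CH2Cl2, 0 °C to rt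
Reagents that add atoms: tert-butyldimethylsilyl chloride (TBSCl), CC(C)(C)[Si](C)(C)Cl
Why: Standard imidazole-mediated silylation of a primary alcohol, to which the allene is inert.

Step 4
Reactants: 3 16-[(tert-butyldimethylsilyl)oxy]hexadecanal; 5 (buta-2,3-dien-1-yloxy)(tert-butyl)dimethylsilane
Product: 7 (3R,4S)-19-[(tert-butyldimethylsilyl)oxy]-3-{[(tert-butyldimethylsilyl)oxy]methyl}-2-(4,4,5,5-tetramethyl-1,3,2-dioxaborolan-2-yl)nonadec-1-en-4-ol, via O-boryl ether 6 (not isolated)
Conditions: CuCl (5 mol %), (R,R)-Ph-BPE (6 mol %), NaOtBu (20 mol %), B2pin2 (1.1 equiv), 5 (1.5 equiv), THF, 22 °C; then aqueous NH4Cl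
Reagents that add atoms: bis(pinacolato)diboron (B2pin2), CC1(C)OB(OC1(C)C)B1OC(C)(C)C(C)(C)O1
Why: Copper-catalysed borylative allene–aldehyde coupling: the ligated Cu–B(pin) adds across the terminal C=C of 5 anti to the CH2OTBS group to give a (Z)-2-boryl-allylcopper, which adds through its γ-carbon to 3 in a closed chair transition state, so the Z geometry should set the 3,4-syn diad and the chiral bisphosphine the absolute configuration.

Step 5
Reactants: 7 (3R,4S)-19-[(tert-butyldimethylsilyl)oxy]-3-{[(tert-butyldimethylsilyl)oxy]methyl}-2-(4,4,5,5-tetramethyl-1,3,2-dioxaborolan-2-yl)nonadec-1-en-4-ol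
Product: 8 (3R,4S)-19-[(tert-butyldimethylsilyl)oxy]-3-{[(tert-butyldimethylsilyl)oxy]methyl}-2-(4,4,5,5-tetramethyl-1,3,2-dioxaborolan-2-yl)nonadec-1-en-4-yl methanesulfonate
Conditions: MsCl, Et3N, CH2Cl2, −10 to 0 °C
Reagents that add atoms: methanesulfonyl chloride (MsCl), CS(=O)(=O)Cl
Why: Mesylation of a secondary alcohol (sulfene pathway) forms only the O–S bond, so C4 keeps its configuration and the alkenyl boronate is not affected.

Step 6
Reactants: 8 (3R,4S)-19-[(tert-butyldimethylsilyl)oxy]-3-{[(tert-butyldimethylsilyl)oxy]methyl}-2-(4,4,5,5-tetramethyl-1,3,2-dioxaborolan-2-yl)nonadec-1-en-4-yl methanesulfonate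
Product: 10 (4R,5R)-4-{[(tert-butyldimethylsilyl)oxy]methyl}-5-{15-[(tert-butyldimethylsilyl)oxy]pentadecyl}-3-methylideneoxolan-2-one, via potassium acrylate 9 (not isolated)
Conditions: (IPr)CuCl [IPr = 1,3-bis(2,6-diisopropylphenyl)imidazol-2-ylidene] (5 mol %), KOtBu (1.1 equiv), CO2 (1 atm), THF, 70 °C; then DMF co-solvent, 70 °C
Reagents that add atoms: carbon dioxide, O=C=O
Why: KOtBu turns (IPr)CuCl into (IPr)CuOtBu, which transmetalates the alkenyl–B(pin) bond of 8 to an alkenylcopper of monovalent copper; CO2 inserts into the Cu–C(sp2) bond (new C3–C2 bond) and alkoxide exchange releases potassium acrylate 9 and returns the catalyst. The closest known reaction type is the NHC–copper-catalysed carboxylation of aryl- and alkenylboronic esters with CO2, here coupled in the same flask to a classical intramolecular carboxylate O-alkylation. The oxolanone ring closes by 5-exo-tet attack of the carboxylate oxygen of 9 on C5 with loss of mesylate (new O1–C5 bond). C5 is set by Walden inversion of the (4S)-mesylate, so the syn open-chain diad becomes the 4,5-trans lactone with (5R) configuration, while C4, set in step 4, is not touched. The step needs substitution to beat E2 elimination and protodeboronation: free alkoxide is buffered as tert-butyl carbonate under CO2, the displacement is intramolecular and five-membered, and C4 carries CH2OTBS rather than an ester, so no E1cB path exists. The exocyclic methylidene is already in place as the alkenyl CH2, so no later methylenation is needed.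

Step 7
Reactants: 10 (4R,5R)-4-{[(tert-butyldimethylsilyl)oxy]methyl}-5-{15-[(tert-butyldimethylsilyl)oxy]pentadecyl}-3-methylideneoxolan-2-one
Product: 12 (2R,3S)-2-(14-carboxytetradecyl)-4-methylidene-5-oxooxolane-3-carboxylic acid, via diol 11 (not isolated)
Conditions: Jones reagent (CrO3, H2SO4, H2O), acetone, 0 °C to rt
Reagents that add atoms: water, O
Why: Jones oxidation: the aqueous sulfuric acid should cleave both primary TBS ethers to diol 11 and hexavalent chromium should oxidise both primary alcohols through their aldehyde hydrates to the carboxylic acids, conditions that an α-methylidene lactone tolerates and that leave the trans C4/C5 stereocentres in place.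

Compound list
1 | hexadecane-1,16-diol | OCCCCCCCCCCCCCCCCO | starting material
2 | 16-[(tert-butyldimethylsilyl)oxy]hexadecan-1-ol | OCCCCCCCCCCCCCCCCO[Si](C)(C)C(C)(C)C | intermediate
3 | 16-[(tert-butyldimethylsilyl)oxy]hexadecanal | O=CCCCCCCCCCCCCCCCO[Si](C)(C)C(C)(C)C | intermediate
4 | buta-2,3-dien-1-ol | C=C=CCO | starting material
5 | (buta-2,3-dien-1-yloxy)(tert-butyl)dimethylsilane | C=C=CCO[Si](C)(C)C(C)(C)C | intermediate
6 | O-boryl ether of 7: 2-{[(3R,4S)-19-[(tert-butyldimethylsilyl)oxy]-3-{[(tert-butyldimethylsilyl)oxy]methyl}-2-(4,4,5,5-tetramethyl-1,3,2-dioxaborolan-2-yl)nonadec-1-en-4-yl]oxy}-4,4,5,5-tetramethyl-1,3,2-dioxaborolane | C=C(B1OC(C)(C)C(C)(C)O1)[C@H](CO[Si](C)(C)C(C)(C)C)[C@@H](OB1OC(C)(C)C(C)(C)O1)CCCCCCCCCCCCCCCO[Si](C)(C)C(C)(C)C | intermediate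
7 | (3R,4S)-19-[(tert-butyldimethylsilyl)oxy]-3-{[(tert-butyldimethylsilyl)oxy]methyl}-2-(4,4,5,5-tetramethyl-1,3,2-dioxaborolan-2-yl)nonadec-1-en-4-ol (3,4-syn) | C=C(B1OC(C)(C)C(C)(C)O1)[C@H](CO[Si](C)(C)C(C)(C)C)[C@@H](O)CCCCCCCCCCCCCCCO[Si](C)(C)C(C)(C)C | intermediate
8 | (3R,4S)-19-[(tert-butyldimethylsilyl)oxy]-3-{[(tert-butyldimethylsilyl)oxy]methyl}-2-(4,4,5,5-tetramethyl-1,3,2-dioxaborolan-2-yl)nonadec-1-en-4-yl methanesulfonate | C=C(B1OC(C)(C)C(C)(C)O1)[C@H](CO[Si](C)(C)C(C)(C)C)[C@@H](OS(C)(=O)=O)CCCCCCCCCCCCCCCO[Si](C)(C)C(C)(C)C | intermediate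
9 | potassium (3R,4S)-19-[(tert-butyldimethylsilyl)oxy]-3-{[(tert-butyldimethylsilyl)oxy]methyl}-4-(methanesulfonyloxy)-2-methylidenenonadecanoate | C=C(C(=O)[O-])[C@H](CO[Si](C)(C)C(C)(C)C)[C@@H](OS(C)(=O)=O)CCCCCCCCCCCCCCCO[Si](C)(C)C(C)(C)C.[K+] | intermediate
10 | (4R,5R)-4-{[(tert-butyldimethylsilyl)oxy]methyl}-5-{15-[(tert-butyldimethylsilyl)oxy]pentadecyl}-3-methylideneoxolan-2-one (4,5-trans) | C=C1C(=O)O[C@H](CCCCCCCCCCCCCCCO[Si](C)(C)C(C)(C)C)[C@H]1CO[Si](C)(C)C(C)(C)C | intermediate
11 | (4R,5R)-4-(hydroxymethyl)-5-(15-hydroxypentadecyl)-3-methylideneoxolan-2-one | C=C1C(=O)O[C@H](CCCCCCCCCCCCCCCO)[C@H]1CO | intermediate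
12 | (2R,3S)-2-(14-carboxytetradecyl)-4-methylidene-5-oxooxolane-3-carboxylic acid | C=C1C(=O)O[C@H](CCCCCCCCCCCCCCC(=O)O)[C@H]1C(=O)O | target

Total step count: 7. Longest linear sequence: 6 steps (steps 1, 2, 4, 5, 6, 7).

Steps most likely to fail

Step 6. E2 elimination of the secondary mesylate toward a conjugated diene, or protodeboronation, may outrun transmetalation and CO2 insertion. The fallback sets out from 7 and comes back at 10. Iododeboronation of 7 (NaOH, I2, THF, 0 °C) should give (3R,4S)-19-[(tert-butyldimethylsilyl)oxy]-3-{[(tert-butyldimethylsilyl)oxy]methyl}-2-iodononadec-1-en-4-ol F1, and mesylation (MsCl, Et3N, CH2Cl2) the iodo mesylate F2. Iodine–magnesium exchange with iPrMgCl·LiCl (THF, −20 °C) should give the alkenylmagnesium chloride F3, which CO2 gas converts into the chloromagnesium acrylate F4. Warming with DMF should close F4 to 10 by the same 5-exo-tet displacement with inversion. Both ring bonds are still made from CO2 in one flask, but through a polar organomagnesium carboxylation instead of boron-to-copper transmetalation.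

Step 4. β-Silyloxy elimination from the allylcopper after 1,3-metal shift (giving a 2-boryl-1,3-diene) may compete with carbonyl addition, and allylcopper isomerisation may erode the syn and enantiomeric selectivity. The fallback sets out from 5 (with 3) and comes back at 6, hence 7 on work-up. Diboration of the terminal C=C of 5 with B2pin2 under zerovalent platinum catalysis (Pt(dba)2, PCy3, toluene, 50 °C) should give (Z)-tert-butyldimethyl{[3,4-bis(4,4,5,5-tetramethyl-1,3,2-dioxaborolan-2-yl)but-2-en-1-yl]oxy}silane F5. Allylboration of 3 with F5 under a chiral phosphoric acid (TRIP, toluene, −30 °C) passes through a boron-centred chair, so the Z geometry should again give the syn adduct, here directly as O-boryl ether 6. No allylcopper is formed, so the elimination path is closed.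

Step 7. Under the strongly acidic one-pot conditions, the transient C4 aldehyde may lose configuration or let the exocyclic alkene move into the ring, and silyl cleavage may lag behind oxidation. The fallback sets out from 10 and comes back at 12. HF·pyridine (THF, 0 °C) should give diol 11, now isolated. Dess–Martin periodinane (NaHCO3-buffered CH2Cl2) should give (2R,3S)-4-methylidene-5-oxo-2-(15-oxopentadecyl)oxolane-3-carbaldehyde F6, used crude. Pinnick oxidation (NaClO2, NaH2PO4, 2-methyl-2-butene, t-BuOH–H2O) should then give 12 under buffered, nearly neutral conditions.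

Further compounds
F1 | step 6 | (3R,4S)-19-[(tert-butyldimethylsilyl)oxy]-3-{[(tert-butyldimethylsilyl)oxy]methyl}-2-iodononadec-1-en-4-ol | C=C(I)[C@H](CO[Si](C)(C)C(C)(C)C)[C@@H](O)CCCCCCCCCCCCCCCO[Si](C)(C)C(C)(C)C
F2 | step 6 | (3R,4S)-19-[(tert-butyldimethylsilyl)oxy]-3-{[(tert-butyldimethylsilyl)oxy]methyl}-2-iodononadec-1-en-4-yl methanesulfonate | C=C(I)[C@H](CO[Si](C)(C)C(C)(C)C)[C@@H](OS(C)(=O)=O)CCCCCCCCCCCCCCCO[Si](C)(C)C(C)(C)C
F3 | step 6 | chloro{(3R,4S)-19-[(tert-butyldimethylsilyl)oxy]-3-{[(tert-butyldimethylsilyl)oxy]methyl}-4-(methanesulfonyloxy)nonadec-1-en-2-yl}magnesium | C=C([Mg]Cl)[C@H](CO[Si](C)(C)C(C)(C)C)[C@@H](OS(C)(=O)=O)CCCCCCCCCCCCCCCO[Si](C)(C)C(C)(C)C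
F4 | step 6 | chloromagnesium (3R,4S)-19-[(tert-butyldimethylsilyl)oxy]-3-{[(tert-butyldimethylsilyl)oxy]methyl}-4-(methanesulfonyloxy)-2-methylidenenonadecanoate | C=C(C(=O)[O-])[C@H](CO[Si](C)(C)C(C)(C)C)[C@@H](OS(C)(=O)=O)CCCCCCCCCCCCCCCO[Si](C)(C)C(C)(C)C.[Mg+2].[Cl-]
F5 | step 4 | (Z)-tert-butyldimethyl{[3,4-bis(4,4,5,5-tetramethyl-1,3,2-dioxaborolan-2-yl)but-2-en-1-yl]oxy}silane | CC1(C)OB(C/C(B2OC(C)(C)C(C)(C)O2)=C\CO[Si](C)(C)C(C)(C)C)OC1(C)C
F6 | step 7 | (2R,3S)-4-methylidene-5-oxo-2-(15-oxopentadecyl)oxolane-3-carbaldehyde | C=C1C(=O)O[C@H](CCCCCCCCCCCCCCC=O)[C@H]1C=O
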